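The labels are: cyclopentane C1(OAc)–C2–C3(Me)–C9(H)–C10(OH,iPr); cycloheptene C3–C4(OH)–C5–C6(Me)=C7–C8(OAr)–C9. The ring-fusion bond C3–C9 is made by a semipinacol 1,2-shift. (S)-Wieland–Miescher ketone gives a trans-decalin in which C3 is still bonded to C8, with a tertiary C8 hydroxyl and an equatorial C9 mesylate. Base moves C3 from C8 to C9: one ring contracts to the cyclopentane, the other expands to the seven-membered ring, the C8 carbonyl appears and C9 is set, cis-fused. The step exploits the C8 oxygen beside C9 and the quaternary C3. Enone methylation, esterification and convex-face dihydroxylation of a C1=C10 isopropyl alkene finish the synthesis.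

Key step: step 7

Remarks on the chemistry:
- (S)-Wieland–Miescher ketone is taken as a commercial compound.
- The labels C1–C10 stay on the same atoms in every intermediate. In the decalins, ring A is C3–C4–C5–C6–C7–C8 and ring B is C3–C2–C1–C10–C9–C8.
- β is the face of the C3 methyl group, α the opposite face.
- TBS = tert-butyldimethylsilyl, PMB = 4-methoxybenzyl, Ms = methanesulfonyl, Tf = trifluoromethanesulfonyl.

Step 1
Reactants: 1 (S)-Wieland–Miescher ketone
Product: 2 C4 β-hydroxy enone
Conditions: NaBH4 (0.3 equiv), EtOH, −10 °C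
Reagents that add atoms: none
Why: Chemoselective borohydride reduction: the saturated C4 ketone is more electrophilic than the conjugated C10 carbonyl, and hydride adds anti to the angular methyl group, which sets the C4 hydroxyl cis (β) to that methyl.

Step 2
Reactants: 2 C4 β-hydroxy enone
Product: 3 C4 TBS ether of the enone
Conditions: TBSCl, imidazole, DMF, 40 °C
Reagents that add atoms: tert-butyldimethylsilyl chloride, CC(C)(C)[Si](C)(C)Cl
Why: Standard silyl ether formation protects the hindered secondary alcohol for all later base and hydride steps.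

Step 3
Reactants: 3 C4 TBS ether of the enone
Product: 4 C10 β-allylic alcohol
Conditions: NaBH4, CeCl3·7H2O, MeOH, −78 to 0 °C
Reagents that add atoms: none
Why: Luche reduction gives clean 1,2-reduction; axial hydride delivery on the α face (away from the axial C3 methyl) should give the equatorial β-alcohol at C10, a temporary stereocenter that step 14 removes.

Step 4
Reactants: 4 C10 β-allylic alcohol
Product: 5 C10 PMB ether
Conditions: NaH, 4-methoxybenzyl chloride, Bu4NI (cat.), THF/DMF, 0 °C to rt
Reagents that add atoms: 4-methoxybenzyl chloride, COc1ccc(CCl)cc1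
Why: Williamson etherification masks the C10 oxygen as an ether that cannot act as an alkoxide in step 7 and can be removed oxidatively in step 13.

Step 5
Reactants: 5 C10 PMB ether
Product: 6 trans-decalin C8,C9 α,α-diol
Conditions: OsO4 (5 mol %), N-methylmorpholine N-oxide, acetone/H2O, 40 °C
Reagents that add atoms: osmium tetroxide, O=[Os](=O)(=O)=O; N-methylmorpholine N-oxide, C[N+]1([O-])CCOCC1; water, O
Why: Upjohn dihydroxylation adds both oxygens syn from the α face, anti to the axial C3 methyl and to the allylic C10 ether; this sets C8 (axial tertiary OH) and C9 (equatorial secondary OH) and makes the ring fusion trans.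

Step 6
Reactants: 6 trans-decalin C8,C9 α,α-diol
Product: 7 C9 mesylate
Conditions: MsCl, Et3N, DMAP (cat.), CH2Cl2, 0 °C
Reagents that add atoms: methanesulfonyl chloride, CS(=O)(=O)Cl
Why: Sulfonylation is selective for the secondary C9 hydroxyl because the tertiary C8 hydroxyl does not react under these conditions.

Step 7
Reactants: 7 C9 mesylate
Product: 8 cis-fused hydroazulen-8-one
Conditions: KOtBu (1.05 equiv), THF, 0 °C to rt
Reagents that add atoms: none
Why: Deprotonation of the tertiary C8 hydroxyl gives an alkoxide that pushes the anti-periplanar ring bond C8–C3 onto C9 as the mesylate leaves, a concerted semipinacol 1,2-alkyl shift that forms C3–C9 and the C8 ketone. The closest known reaction type is the base-induced pinacol-type rearrangement of vicinal diol monosulfonates, the classical way to turn a decalin into a hydroazulene. The five-membered ring (C1–C2–C3–C9–C10) closes by contraction of ring B through backside displacement at C9 in a three-centre transition state, and the seven-membered ring forms in the same event by insertion of C9 between C8 and C3 of ring A. C9 is the only new stereocenter: C3 enters anti to the α-mesylate (inversion, H9 stays β) and migrates with retention, which should give the cis ring fusion. The step needs migration of C3 and not of C7 or C1: the rigid trans-decalin holds the equatorial C9–OMs bond anti-periplanar only to the ring bonds C8–C3 and C10–C1, and only C8 carries an alkoxide because the C10 oxygen is an ether. One equivalent of base is consumed in the shift, so the new ketone should not be enolised at C9.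

Step 8
Reactants: 8 cis-fused hydroazulen-8-one
Product: 10 C6=C7 enone, via trimethylsilyl enol ether 9 (not isolated)
Conditions: LiN(i-Pr)2, Me3SiCl, THF, −78 °C; then Pd(OAc)2, MeCN, rt
Reagents that add atoms: trimethylsilyl chloride, C[Si](C)(C)Cl (silyl group of intermediate 9 only)
Why: Kinetic enolisation removes a C7 proton (the C9 methine is hindered), and Saegusa–Ito oxidation of the silyl enol ether gives the C6=C7 enone.

Step 9
Reactants: 10 C6=C7 enone
Product: 12 C6-methyl enone, via methylated silyl enol ether 11 (not isolated)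
Conditions: MeLi (2 equiv), CuI, Et2O, 0 °C (gives Me2CuLi); then 10, Me3SiCl, THF, −78 °C; then crude 11, Pd(OAc)2, MeCN, rt
Reagents that add atoms: lithium dimethylcuprate, [Li+].C[Cu-]C; methyllithium, C[Li]; trimethylsilyl chloride, C[Si](C)(C)Cl (silyl group of intermediate 11 only)
Why: Chlorosilane-accelerated conjugate addition of the Gilman cuprate puts the methyl group on C6, and Saegusa–Ito oxidation restores the C6=C7 double bond, so the C6 stereocenter of 11 is lost again.

Step 10
Reactants: 12 C6-methyl enone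
Product: 13 C8 α-allylic alcohol
Conditions: NaBH4, CeCl3·7H2O, MeOH, −78 °C
Reagents that add atoms: none
Why: Luche 1,2-reduction; hydride should add to C8 from the β face, anti to the cyclopentane carbon C10 on C9, which sets the C8 hydroxyl α.

Step 11
Reactants: 14 4-hydroxybenzoic acid
Product: 16 4-(tert-butyldimethylsilyloxy)benzoic acid, via bis-silylated hydroxybenzoate 15 (not isolated)
Conditions: TBSCl (2.2 equiv), imidazole, DMF, rt; then AcOH/THF/H2O, rt
Reagents that add atoms: tert-butyldimethylsilyl chloride, CC(C)(C)[Si](C)(C)Cl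
Why: Exhaustive silylation followed by selective hydrolysis of the far more labile silyl ester leaves the phenol protected and the acid free.

Step 12
Reactants: 13 C8 α-allylic alcohol; 16 4-(tert-butyldimethylsilyloxy)benzoic acid
Product: 17 C8 α-aroyl ester
Conditions: DCC, DMAP, CH2Cl2, rt
Reagents that add atoms: none
Why: Steglich esterification acylates the only free hydroxyl with retention at C8.

Step 13
Reactants: 17 C8 α-aroyl ester
Product: 18 C10 β-alcohol
Conditions: DDQ, CH2Cl2/pH 7 buffer, 0 °C to rt
Reagents that add atoms: none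
Why: DDQ oxidises the electron-rich benzylic ether to an oxocarbenium ion that water hydrolyses, while the silyl ethers, the ester and the alkene are inert.

Step 14
Reactants: 18 C10 β-alcohol
Product: 19 C10 ketone
Conditions: Dess–Martin periodinane, CH2Cl2, rt
Reagents that add atoms: none
Why: Dess–Martin oxidation is neutral, so the β-aroyloxy ketone should form without elimination or epimerisation at C9.

Step 15
Reactants: 19 C10 ketone
Product: 20 C1=C10 enol triflate
Conditions: KN(SiMe3)2, THF, −78 °C (ketone added to the base); then PhNTf2, −78 to 0 °C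
Reagents that add atoms: N-phenylbis(trifluoromethanesulfonimide), O=S(=O)(N(c1ccccc1)S(=O)(=O)C(F)(F)F)C(F)(F)F
Why: Kinetic deprotonation with a bulky amide base takes the accessible C1 proton, not the hindered C9 methine, and O-triflation of that enolate fixes the C1=C10 double bond.

Step 16
Reactants: 20 C1=C10 enol triflate
Product: 21 C10-isopropyl cyclopentene
Conditions: i-PrMgCl, Fe(acac)3 (5 mol %), THF/N-methylpyrrolidone, −30 °C
Reagents that add atoms: isopropylmagnesium chloride, CC(C)[Mg]Cl
Why: Iron-catalysed Kumada-type coupling of an alkenyl triflate with a secondary Grignard reagent is faster than addition to the aryl ester at this temperature and places the isopropyl group on C10.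

Step 17
Reactants: 21 C10-isopropyl cyclopentene
Product: 22 C1,C10 β,β-diol
Conditions: OsO4 (5 mol %), N-methylmorpholine N-oxide, acetone/H2O, 0 °C
Reagents that add atoms: osmium tetroxide, O=[Os](=O)(=O)=O; N-methylmorpholine N-oxide, C[N+]1([O-])CCOCC1; water, O
Why: Upjohn dihydroxylation should prefer the electron-rich cyclopentene over the C6=C7 alkene (deactivated by the allylic ester); syn addition from the convex β face, away from the seven-membered ring, sets C1 and C10 with both hydroxyls β and the isopropyl group α.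

Step 18
Reactants: 22 C1,C10 β,β-diol
Product: 23 C1 acetate
Conditions: Ac2O, pyridine, DMAP (cat.), CH2Cl2, 0 °C to rt
Reagents that add atoms: acetic anhydride, CC(=O)OC(C)=O
Why: Acetylation is selective for the secondary C1 hydroxyl because the tertiary C10 hydroxyl is inert under these conditions.

Step 19
Reactants: 23 C1 acetate
Product: 24 target CNP0146780.2
Conditions: HF·pyridine, THF/pyridine, 0 °C to rt
Reagents that add atoms: none
Why: Buffered fluoride desilylation frees the C4 hydroxyl and the phenol without touching the acetate, the benzoate or the tertiary alcohol.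

Compound list
1 | (S)-Wieland–Miescher ketone, (8aS)-8a-methyl-3,4,8,8a-tetrahydronaphthalene-1,6(2H,7H)-dione | C1C[C@]2(C)C(=O)CCCC2=CC1=O | starting material
2 | (4aS,5S)-5-hydroxy-4a-methyl-4,4a,5,6,7,8-hexahydronaphthalen-2(3H)-one (C4 β-OH, cis to the C3 methyl) | C1C[C@]2(C)[C@@H](O)CCCC2=CC1=O | intermediate
3 | C4 β-TBS ether of 2 | C1C[C@]2(C)[C@@H](O[Si](C)(C)C(C)(C)C)CCCC2=CC1=O | intermediate
4 | (2S,4aS,5S)-5-(tert-butyldimethylsilyloxy)-4a-methyl-2,3,4,4a,5,6,7,8-octahydronaphthalen-2-ol (C10 β-OH, C8=C9 alkene) | C1C[C@]2(C)[C@@H](O[Si](C)(C)C(C)(C)C)CCCC2=C[C@H]1O | intermediate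
5 | C10 β-PMB ether of 4 | C1C[C@]2(C)[C@@H](O[Si](C)(C)C(C)(C)C)CCCC2=C[C@H]1OCc3ccc(OC)cc3 | intermediate
6 | trans-decalin diol: C3 β-Me, C4 β-OTBS, C8 α-OH (tertiary, axial), C9 α-OH (equatorial), C10 β-OPMB | C1C[C@]2(C)[C@@H](O[Si](C)(C)C(C)(C)C)CCC[C@@]2(O)[C@H](O)[C@H]1OCc3ccc(OC)cc3 | intermediate
7 | C9 α-mesylate of 6 | C1C[C@]2(C)[C@@H](O[Si](C)(C)C(C)(C)C)CCC[C@@]2(O)[C@H](OS(C)(=O)=O)[C@H]1OCc3ccc(OC)cc3 | intermediate
8 | cis-fused hydroazulenone: C8 ketone, C9 β-H, C3 β-Me, C4 β-OTBS, C10 β-OPMB | C1C[C@]2(C)[C@@H](O[Si](C)(C)C(C)(C)C)CCCC(=O)[C@@H]2[C@H]1OCc3ccc(OC)cc3 | intermediate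
9 | C7=C8 trimethylsilyl enol ether of 8 | C1C[C@]2(C)[C@@H](O[Si](C)(C)C(C)(C)C)CCC=C(O[Si](C)(C)C)[C@@H]2[C@H]1OCc3ccc(OC)cc3 | intermediate
10 | C6=C7 enone (C8 ketone) | C1C[C@]2(C)[C@@H](O[Si](C)(C)C(C)(C)C)CC=CC(=O)[C@@H]2[C@H]1OCc3ccc(OC)cc3 | intermediate
11 | C6-methyl C7=C8 trimethylsilyl enol ether (C6 methyl drawn α, anti to the C4 silyloxy group; this center is lost in the same step) | C1C[C@]2(C)[C@@H](O[Si](C)(C)C(C)(C)C)C[C@H](C)C=C(O[Si](C)(C)C)[C@@H]2[C@H]1OCc3ccc(OC)cc3 | intermediate
12 | C6-methyl C6=C7 enone (C8 ketone) | C1C[C@]2(C)[C@@H](O[Si](C)(C)C(C)(C)C)CC(C)=CC(=O)[C@@H]2[C@H]1OCc3ccc(OC)cc3 | intermediate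
13 | C8 α-allylic alcohol | C1C[C@]2(C)[C@@H](O[Si](C)(C)C(C)(C)C)CC(C)=C[C@H](O)[C@@H]2[C@H]1OCc3ccc(OC)cc3 | intermediate
14 | 4-hydroxybenzoic acid | OC(=O)c1ccc(O)cc1 | starting material
15 | tert-butyldimethylsilyl 4-(tert-butyldimethylsilyloxy)benzoate | CC(C)(C)[Si](C)(C)OC(=O)c1ccc(O[Si](C)(C)C(C)(C)C)cc1 | intermediate
16 | 4-(tert-butyldimethylsilyloxy)benzoic acid | OC(=O)c1ccc(O[Si](C)(C)C(C)(C)C)cc1 | intermediate
17 | C8 α-[4-(TBS-oxy)benzoate], C10 β-OPMB, C4 β-OTBS | C1C[C@]2(C)[C@@H](O[Si](C)(C)C(C)(C)C)CC(C)=C[C@H](OC(=O)c3ccc(O[Si](C)(C)C(C)(C)C)cc3)[C@@H]2[C@H]1OCc4ccc(OC)cc4 | intermediate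
18 | C10 β-alcohol (PMB removed) | C1C[C@]2(C)[C@@H](O[Si](C)(C)C(C)(C)C)CC(C)=C[C@H](OC(=O)c3ccc(O[Si](C)(C)C(C)(C)C)cc3)[C@@H]2[C@H]1O | intermediate
19 | C10 ketone | C1C[C@]2(C)[C@@H](O[Si](C)(C)C(C)(C)C)CC(C)=C[C@H](OC(=O)c3ccc(O[Si](C)(C)C(C)(C)C)cc3)[C@@H]2C1=O | intermediate
20 | C1=C10 enol triflate | C=1C[C@]2(C)[C@@H](O[Si](C)(C)C(C)(C)C)CC(C)=C[C@H](OC(=O)c3ccc(O[Si](C)(C)C(C)(C)C)cc3)[C@@H]2C=1OS(=O)(=O)C(F)(F)F | intermediate
21 | C10-isopropyl C1=C10 cyclopentene | C=1C[C@]2(C)[C@@H](O[Si](C)(C)C(C)(C)C)CC(C)=C[C@H](OC(=O)c3ccc(O[Si](C)(C)C(C)(C)C)cc3)[C@@H]2C=1C(C)C | intermediate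
22 | C1 β-OH, C10 β-OH (tertiary), C10 α-isopropyl diol | O[C@H]1C[C@]2(C)[C@@H](O[Si](C)(C)C(C)(C)C)CC(C)=C[C@H](OC(=O)c3ccc(O[Si](C)(C)C(C)(C)C)cc3)[C@@H]2[C@]1(O)C(C)C | intermediate
23 | C1 β-acetate of 22 | CC(=O)O[C@H]1C[C@]2(C)[C@@H](O[Si](C)(C)C(C)(C)C)CC(C)=C[C@H](OC(=O)c3ccc(O[Si](C)(C)C(C)(C)C)cc3)[C@@H]2[C@]1(O)C(C)C | intermediate
24 | CNP0146780.2: C1 β-OAc, C3 β-Me, C4 β-OH, C6=C7, C8 α-(4-hydroxybenzoate), C9 β-H, C10 β-OH and α-isopropyl | CC(=O)O[C@H]1C[C@]2(C)[C@@H](O)CC(C)=C[C@H](OC(=O)c3ccc(O)cc3)[C@@H]2[C@]1(O)C(C)C | target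

Total step count: 19. Longest linear sequence: 18 steps (steps 1–10 and 12–19); step 11 is a one-step side branch.

Steps most likely to fail

1. Step 15. What may go wrong: enolisation toward C9 instead of C1, followed by β-elimination of the C8 aroyloxy group or epimerisation of the ring fusion. The fallback avoids any enolate and sets out from ketone 19. Condensation with 1,2-bis(tert-butyldimethylsilyl)hydrazine (Sc(OTf)3 cat., CH2Cl2) should give the N-silyl hydrazone F1. Iodine and tetramethylguanidine (Barton vinyl iodide synthesis) should then give the less substituted alkenyl iodide F2. Negishi coupling of F2 with i-PrZnBr (PdCl2(dppf) cat., THF) comes back to the route at 21, so 20 is bypassed.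

2. Step 17. What may go wrong: poor facial selectivity, with osmylation on the concave α face. The fallback is a Woodward cis-hydroxylation, which delivers both oxygens to the face opposite to the first electrophilic attack; it sets out from 21. Iodine and AgOAc in AcOH should add iodine to the less hindered face at C1 and acetate to C10 from the other face, giving the trans iodo acetate F3. Warming F3 with AgOAc in wet AcOH should displace the iodide with participation of the neighbouring acetate, and hydrolysis of the bridged cation, with the acetyl group settling on the less hindered secondary oxygen under the acidic conditions, should give 23, where the fallback comes back to the route, so 22 is bypassed.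

3. Step 10. What may go wrong: poor facial selectivity in the hydride delivery to C8 (attack from the α face). The fallback sets out from enone 12. The C8 β-alcohol F4 that forms in that case is esterified with acid 16 under Mitsunobu conditions (PPh3, diisopropyl azodicarboxylate, toluene). This inverts C8 and comes back to the route at ester 17, so 13 is bypassed.

Further compounds
F1 | step 15 | N-(tert-butyldimethylsilyl) hydrazone of ketone 19 (silylamino group anti to C9) | C1C[C@]2(C)[C@@H](O[Si](C)(C)C(C)(C)C)CC(C)=C[C@H](OC(=O)c3ccc(O[Si](C)(C)C(C)(C)C)cc3)[C@@H]2/C1=N/N[Si](C)(C)C(C)(C)C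
F2 | step 15 | C10 iodo C1=C10 alkene | C=1C[C@]2(C)[C@@H](O[Si](C)(C)C(C)(C)C)CC(C)=C[C@H](OC(=O)c3ccc(O[Si](C)(C)C(C)(C)C)cc3)[C@@H]2C=1I
F3 | step 17 | trans iodo acetate: C1 α-iodide, C10 β-acetate, C10 α-isopropyl | I[C@@H]1C[C@]2(C)[C@@H](O[Si](C)(C)C(C)(C)C)CC(C)=C[C@H](OC(=O)c3ccc(O[Si](C)(C)C(C)(C)C)cc3)[C@@H]2[C@]1(OC(C)=O)C(C)C
F4 | step 10 | C8 β-allylic alcohol (C8 epimer of 13) | C1C[C@]2(C)[C@@H](O[Si](C)(C)C(C)(C)C)CC(C)=C[C@@H](O)[C@@H]2[C@H]1OCc3ccc(OC)cc3
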